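The ratio I reckoned for these flasks was the time in the flask over the time that open intermediate and target need to drain together into the isomer of the product.

    starting material + partner → open intermediate + by-product (k1 = 3.3 M⁻¹ s⁻¹, Ea1 = 54.0 kJ mol⁻¹)
    open intermediate ⇌ target (K2 = 0.34, k2 = 0.092 s⁻¹, Ea2 = 79.0 kJ mol⁻¹, ΔH2 = −18.0 kJ mol⁻¹)
    open intermediate ⇌ isomer of the product (K3 = 11, k3 = 0.034 s⁻¹, Ea3 = 98.0 kJ mol⁻¹, ΔH3 = 32.0 kJ mol⁻¹)
    open intermediate + capture agent → trapped intermediate (k4 = 0.15 M⁻¹ s⁻¹, Ea4 = 49.0 kJ mol⁻¹)
    partner + protic impurity → quenched reagent (k5 = 0.90 M⁻¹ s⁻¹, Ea5 = 45.0 kJ mol⁻¹)
    2 starting material → self-condensation product (k6 = 0.33 M⁻¹ s⁻¹, Ea6 = 59.0 kJ mol⁻¹)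
    (constants at 60 °C)

| setting | Tuesday's | Monday's | Friday's | Thursday's |
|---|---|---|---|---|
| starting material | 0.18 M | 0.18 M | 0.18 M | 0.18 M |
| partner | 0.162 M | 0.162 M | 0.162 M | 0.162 M |
| capture agent | 3.60 mM | 3.60 mM | 3.60 mM | 3.60 mM |
| protic impurity | 9.00 mM | 9.00 mM | 9.00 mM | 9.00 mM |
| temperature | 85 °C | 35 °C | 60 °C |  |
| time | 5.0 min | 5.0 min | 5.0 min | 5.0 min |
| remark |  |  |  | at 35 °C until 2.5 min, from then on at 85 °C |

- in percentages every species weighs as the starting material in it: one self-condensation product counts as two
- a step written with two of one species runs at k times the square of its concentration and takes two of it each time
- the list of constants is for 60 °C, to be carried to other temperatures by the activation energies and enthalpies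

1. the flask with the highest amount of target, in percent of the starting material charged ("all alike" if they lie within 1.5 percentage points) (Tuesday's / Monday's / Friday's / Thursday's / all alike)
2. final target, as a percentage of the starting material charged, in Tuesday's
3. final target, as a percentage of the starting material charged, in Monday's
4. final target, as a percentage of the starting material charged, in Friday's
5. final target, as a percentage of the starting material charged, in Thursday's

I went down the time scales of Monday's, at 35 °C, from the fastest. Starting material and partner meet with a time constant of about 0.136 min, and at the start the step that makes open intermediate uses partner 56 times as fast as the quench does, and starting material 5.2 times as fast as self-condensation does. That second ratio goes with partner over starting material, and, assuming that these two fall side by side, I let it stand and gave the step that makes open intermediate a share of 83.9% of the starting material, which the partner charge of 0.900 equivalents covers. Taking off the whole capture charge, 2.00% of the starting material, left a pool of 81.9% shared among open intermediate, target and isomer.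

The next rung is the step between open intermediate and target, whose relaxation half-life, both ways together, is 0.464 min, short against the 5.0 min in the flask, so in Monday's target follows open intermediate at their equilibrium ratio of 0.576, a pre-equilibrium that puts 36.5% of the pair in target. The last rung is the leak from that pair into the isomer, with a forward constant of 0.116 min⁻¹. Open intermediate is the fraction one over one plus the target ratio of the pair, and the isomer returns at one over its own equilibrium ratio of 4.31, so, as with two tanks joined by a thin pipe, the drain rate is the forward constant times the sum of those two fractions, 0.100 min⁻¹, and its time constant of 10.00 min is longer than the times of both rungs above it. The drain number, this drain rate times the time in the flask, came to 0.501 for Monday's, below one, which is kinetic control: target's final share of the pool is 9.79%, 60.6% of its excess over that share survives, and I reckoned Monday's target at 21.3%.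

Friday's has a drain number of 8.54. In Tuesday's, target over open intermediate falls to 0.216, isomer over open intermediate rises to 24.6, and the number is 104. Both stand far above one, which is thermodynamic control, so I took target as pool times final share, carrying the pool over unchanged as an assumption: 2.26% for Friday's and 0.684% for Tuesday's. Thursday's has 52.0 in its hot part at 85 °C, so I gave it Tuesday's 0.684% as well, and Monday's stood highest on my reckoning.

The forecast named Monday's, with 20% there, 2.2% for Friday's, 0.65% for Tuesday's and 0.67% for Thursday's, holding of Monday's that “the high-barrier drain to the isomer is too slow to finish”. The simulation gave Monday's as the flask with most target, at 22.3%, with Friday's at 2.27%, Tuesday's at 0.678% and Thursday's at 0.698%, so my 21.3% for Monday's lies 1.00 percentage point below it.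

With the backward run from target to open intermediate taken away, Monday's ends at 65.2% instead of 22.3%, and that backward run is the main reason for the difference; it is the tie through which a drain number of 0.501 acts on target. The same flask as Monday's run at 50 °C has ratios of 0.416 and 7.69 and a drain number of 2.85, so 5.78% of the excess survives and Monday's pool, carried over unchanged as an assumption, gives 4.91%. The simulation gives 5.25%.

The constants were drawn at random within sensible limits; the run is a simulation.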